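**Retrosynthetic overview**

1. Feature: in chroman numbering, the pyran atoms O1–C8a–C4a–C4 are a masked ortho-quinone methide (O=C8a–C4a=C4H2) on the pentasubstituted benzene ring, and C3–C2(CH3)(CH2R) is a 1,1-disubstituted alkene; C2 is the only stereocentre.
2. Last disconnection: the C2 arm CH2–C(=O)–CH=C(CH3)2 comes from CH2–C≡C–C(CH3)2OH by Meyer–Schuster rearrangement, run last so that the β-aryloxy ketone never meets base.
3. Key disconnection: C3–C4 and O1–C2 by an asymmetric inverse-demand hetero-Diels–Alder reaction of the ortho-quinone methide with a methallyl alkyne. The pyran ring is the only ring formed; the benzene ring is bought.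
4. Salicyl alcohol: 3,5-dimethoxybenzyl alcohol is palmitoylated, formylated at C2, demethylated next to the aldehyde and hydroxymethylated ortho to the new phenol on a boronate template.
5. Alkene: copper-catalysed coupling of methallyl chloride with 2-methylbut-3-yn-2-ol, then triethylsilyl protection.

Key step: step 7

Assumption: the sense of induction of the chiral acid cannot be predicted for this alkene class, so the catalyst enantiomer that delivers the (2S)-chroman is to be selected by screening; the C7 hydroxymethyl is carried as its palmitate from step 1, because this ester should tolerate the formylation, the BCl3 demethylation and the acid-catalysed cycloaddition better than a benzylic silyl ether and removes a late protecting-group exchange.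

**Route**

Step 1
Reactants: 1 3,5-dimethoxybenzyl alcohol; 2 palmitoyl chloride
Product: 3 3,5-dimethoxybenzyl hexadecanoate
Conditions: Et3N, DMAP (cat.), CH2Cl2, 0 °C to rt
Reagents that add atoms: none
Why: Acylation of the primary benzylic alcohol by the acid chloride (nucleophilic acyl substitution) is routine, and the palmitate then serves as the protecting group of the future C7 hydroxymethyl through all later steps.

Step 2
Reactants: 3 3,5-dimethoxybenzyl hexadecanoate
Product: 5 (2-formyl-3,5-dimethoxyphenyl)methyl hexadecanoate, via iminium chloride 4 (not isolated)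
Conditions: POCl3, DMF, 0 °C to 60 °C; then H2O, 0 °C to rt
Reagents that add atoms: N,N-dimethylformamide CN(C)C=O; water O
Why: Vilsmeier–Haack formylation of the resorcinol dimethyl ether ring should take place ortho to one methoxy group and para to the other (C2, equivalent to C6) and not at the hindered carbon between the two methoxy groups, the ester being inert to the chloroiminium reagent, and water then hydrolyses iminium salt 4.

Step 3
Reactants: 5 (2-formyl-3,5-dimethoxyphenyl)methyl hexadecanoate
Product: 7 (2-formyl-3-hydroxy-5-methoxyphenyl)methyl hexadecanoate, via aryloxydichloroborane 6 (not isolated)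
Conditions: BCl3 (1.2 equiv), CH2Cl2, −78 °C to 0 °C; then H2O
Reagents that add atoms: none
Why: Chelation-controlled Lewis acid demethylation: BCl3 bridges the formyl oxygen and the neighbouring methoxy oxygen, so chloride should remove only that methyl group, while the para methoxy group and the benzylic ester (its CH2 is meta to both ring oxygens and cannot ionise) stay intact.

Step 4
Reactants: 7 (2-formyl-3-hydroxy-5-methoxyphenyl)methyl hexadecanoate
Product: 9 [2-formyl-3-hydroxy-4-(hydroxymethyl)-5-methoxyphenyl]methyl hexadecanoate, via benzodioxaborin 8 (not isolated)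
Conditions: PhB(OH)2, (CH2O)n, EtCO2H (cat.), toluene, reflux, Dean–Stark; then 2,2-dimethylpropane-1,3-diol, rt
Reagents that add atoms: paraformaldehyde (as formaldehyde) C=O
Why: Boronic acid templated ortho-hydroxymethylation of a phenol: the aryl phenylboronate should deliver formaldehyde through a six-membered transition state to the only free ortho carbon, which lies between OH and OCH3 and meta to the formyl group and so remains nucleophilic, the cyclic boronate 8 shields the acid-sensitive salicyl alcohol from diarylmethane formation, and boronate exchange with the diol releases it under neutral conditions.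

Step 5
Reactants: 10 2-methylbut-3-yn-2-ol; 11 3-chloro-2-methylprop-1-ene
Product: 12 2,6-dimethylhept-6-en-3-yn-2-ol
Conditions: CuI (10 mol%), NaI (cat.), K2CO3, DMF, rt
Reagents that add atoms: none
Why: Copper-catalysed coupling of a terminal alkyne with an allylic halide: the copper acetylide formed with carbonate base is alkylated by methallyl chloride (activated by iodide exchange), which should give the skipped enyne without base-induced isomerisation and tolerates the free tertiary alcohol.

Step 6
Reactants: 12 2,6-dimethylhept-6-en-3-yn-2-ol
Product: 13 triethyl[(2,6-dimethylhept-6-en-3-yn-2-yl)oxy]silane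
Conditions: TESOTf, 2,6-lutidine, CH2Cl2, −78 °C to 0 °C
Reagents that add atoms: triethylsilyl trifluoromethanesulfonate CC[Si](CC)(CC)OS(=O)(=O)C(F)(F)F
Why: Silylation of the hindered tertiary alcohol with the silyl triflate and 2,6-lutidine is reliable, and the silyl ether keeps this oxygen from adding to the ortho-quinone methide and from binding the chiral acid in step 7.

Step 7
Reactants: 9 [2-formyl-3-hydroxy-4-(hydroxymethyl)-5-methoxyphenyl]methyl hexadecanoate; 13 triethyl[(2,6-dimethylhept-6-en-3-yn-2-yl)oxy]silane
Product: 15 [(2S)-8-formyl-5-methoxy-2-methyl-2-[4-methyl-4-(triethylsilyloxy)pent-2-yn-1-yl]-3,4-dihydro-2H-chromen-7-yl]methyl hexadecanoate, via ortho-quinone methide 14 (not isolated)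
Conditions: chiral confined imidodiphosphorimidate Brønsted acid (BINOL-derived, 3,3'-diaryl, N-triflyl; 5 mol%; enantiomer chosen to give 2S), 13 (3 equiv), 5 Å molecular sieves, CHCl3, −20 °C to rt, slow addition of 9
Reagents that add atoms: none
Why: Proposed new method: the chiral acid protonates the benzylic hydroxyl of 9, water leaves with help from the ortho methoxy group and the phenol oxygen, and the ortho-quinone methide 14 (O=C8a–C4a=C4H2) stays hydrogen-bonded through its carbonyl oxygen and the C8 formyl group to the chiral anion inside the catalyst pocket. The terminal CH2 of alkene 13 attacks C4 and the quinone methide oxygen captures the developing tertiary cation at C2 in a concerted but asynchronous inverse-demand hetero-Diels–Alder reaction; the closest known reaction types are the chiral Brønsted acid catalysed [4+2] cycloaddition of in situ ortho-quinone methides with styrenes and enol ethers and the uncatalysed cycloaddition with 1,1-dialkylethylenes. The dihydropyran ring is closed by this intermolecular [4+2] cycloaddition (in the stepwise limit by six-membered capture of the C2 cation by the phenolic oxygen), forming C3–C4 and O1–C2. The C2 stereocentre is set by the catalyst alone, whose confined pocket must tell the methyl group from the propargylic CH2 arm (a linear alkyne ending in a bulky silyloxy group) as the alkene approaches the bound heterodiene; this facial discrimination is the unproven point. Regiochemistry is inherent (Markovnikov, the more substituted alkene carbon bonds to oxygen), and chemoselectivity rests on the substrate: the formyl group lowers the LUMO of the heterodiene yet is itself a deactivated, hydrogen-bonded salicylaldehyde carbonyl that should not undergo Prins or carbonyl-ene reaction, the alkyne is far less nucleophilic than the 1,1-disubstituted alkene, and excess alkene with slow addition of 9 should suppress oligomerisation of 14.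

Step 8
Reactants: 15 [(2S)-8-formyl-5-methoxy-2-methyl-2-[4-methyl-4-(triethylsilyloxy)pent-2-yn-1-yl]-3,4-dihydro-2H-chromen-7-yl]methyl hexadecanoate
Product: 16 [(2S)-8-formyl-2-(4-hydroxy-4-methylpent-2-yn-1-yl)-5-methoxy-2-methyl-3,4-dihydro-2H-chromen-7-yl]methyl hexadecanoate
Conditions: HF·pyridine, pyridine, THF, 0 °C to rt
Reagents that add atoms: none
Why: Fluoride-driven cleavage of the Si–O bond with buffered HF·pyridine (desilylation) is mildly acidic, so the palmitate, the aldehyde, the alkyne and the quaternary C2 stereocentre should be untouched.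

Step 9
Reactants: 16 [(2S)-8-formyl-2-(4-hydroxy-4-methylpent-2-yn-1-yl)-5-methoxy-2-methyl-3,4-dihydro-2H-chromen-7-yl]methyl hexadecanoate
Product: 17 [(2S)-8-formyl-5-methoxy-2-methyl-2-(4-methyl-2-oxopent-3-en-1-yl)-3,4-dihydro-2H-chromen-7-yl]methyl hexadecanoate (CNP0228756.1)
Conditions: Ph3PAuNTf2 (2 mol%), MeOH (1 equiv), toluene, rt
Reagents that add atoms: none
Why: Meyer–Schuster rearrangement catalysed by Ph3PAuNTf2: π-activation of the alkyne by the monovalent gold cation and formal 1,3-shift of the tertiary hydroxyl should place the carbonyl on the alkyne carbon next to the C2 methylene and give the β,β-dimethyl enone, and the neutral conditions avoid retro-oxa-Michael opening of the β-aryloxy ketone, which would racemise C2.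

**Compound list**

1 | 3,5-dimethoxybenzyl alcohol | COc1cc(CO)cc(OC)c1 | starting material
2 | palmitoyl chloride (hexadecanoyl chloride) | CCCCCCCCCCCCCCCC(=O)Cl | starting material
3 | 3,5-dimethoxybenzyl hexadecanoate | CCCCCCCCCCCCCCCC(=O)OCc1cc(OC)cc(OC)c1 | intermediate
4 | N-[[2-(hexadecanoyloxymethyl)-4,6-dimethoxyphenyl]methylidene]-N-methylmethanaminium chloride (iminium chloride, formed in the flask) | CCCCCCCCCCCCCCCC(=O)OCc1cc(OC)cc(OC)c1C=[N+](C)C.[Cl-] | intermediate
5 | (2-formyl-3,5-dimethoxyphenyl)methyl hexadecanoate | CCCCCCCCCCCCCCCC(=O)OCc1cc(OC)cc(OC)c1C=O | intermediate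
6 | [3-(dichloroboranyloxy)-2-formyl-5-methoxyphenyl]methyl hexadecanoate (aryloxydichloroborane, formed in the flask) | CCCCCCCCCCCCCCCC(=O)OCc1cc(OC)cc(OB(Cl)Cl)c1C=O | intermediate
7 | (2-formyl-3-hydroxy-5-methoxyphenyl)methyl hexadecanoate | CCCCCCCCCCCCCCCC(=O)OCc1cc(OC)cc(O)c1C=O | intermediate
8 | (8-formyl-5-methoxy-2-phenyl-4H-1,3,2-benzodioxaborin-7-yl)methyl hexadecanoate (benzodioxaborin, formed in the flask) | CCCCCCCCCCCCCCCC(=O)OCc1cc(OC)c2c(c1C=O)OB(c3ccccc3)OC2 | intermediate
9 | [2-formyl-3-hydroxy-4-(hydroxymethyl)-5-methoxyphenyl]methyl hexadecanoate | CCCCCCCCCCCCCCCC(=O)OCc1cc(OC)c(CO)c(O)c1C=O | intermediate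
10 | 2-methylbut-3-yn-2-ol | C#CC(C)(C)O | starting material
11 | 3-chloro-2-methylprop-1-ene | C=C(C)CCl | starting material
12 | 2,6-dimethylhept-6-en-3-yn-2-ol | C=C(C)CC#CC(C)(C)O | intermediate
13 | triethyl[(2,6-dimethylhept-6-en-3-yn-2-yl)oxy]silane | C=C(C)CC#CC(C)(C)O[Si](CC)(CC)CC | intermediate
14 | (2-formyl-5-methoxy-4-methylidene-3-oxocyclohexa-1,5-dien-1-yl)methyl hexadecanoate (ortho-quinone methide, formed in the flask) | CCCCCCCCCCCCCCCC(=O)OCC1=C(C=O)C(=O)C(=C)C(OC)=C1 | intermediate
15 | [(2S)-8-formyl-5-methoxy-2-methyl-2-[4-methyl-4-(triethylsilyloxy)pent-2-yn-1-yl]-3,4-dihydro-2H-chromen-7-yl]methyl hexadecanoate | CCCCCCCCCCCCCCCC(=O)OCc1cc(OC)c2c(c1C=O)O[C@](C)(CC#CC(C)(C)O[Si](CC)(CC)CC)CC2 | intermediate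
16 | [(2S)-8-formyl-2-(4-hydroxy-4-methylpent-2-yn-1-yl)-5-methoxy-2-methyl-3,4-dihydro-2H-chromen-7-yl]methyl hexadecanoate | CCCCCCCCCCCCCCCC(=O)OCc1cc(OC)c2c(c1C=O)O[C@](C)(CC#CC(C)(C)O)CC2 | intermediate
17 | [(2S)-8-formyl-5-methoxy-2-methyl-2-(4-methyl-2-oxopent-3-en-1-yl)-3,4-dihydro-2H-chromen-7-yl]methyl hexadecanoate | CCCCCCCCCCCCCCCC(=O)OCc1cc(OC)c2c(c1C=O)O[C@](C)(CC(=O)C=C(C)C)CC2 | target

**Totals**

Total step count: 9.
Longest linear sequence: 7 steps (steps 1, 2, 3, 4, 7, 8, 9 from compound 1); the alkene branch is 2 steps (steps 5 and 6).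

**Steps most likely to fail**

Step 7 (proposed new method). The catalyst pocket may not discriminate the methyl group from the propargylic CH2 arm, giving poor facial selectivity. Ionisation of the unsubstituted benzylic alcohol may also be slow, so that oligomerisation of the quinone methide or acid-induced migration of the alkene into conjugation with the alkyne competes. The fallback uses known chemistry and sets out from 9 and 13. Heating 9 with excess 13 in o-xylene at about 150 °C in a sealed vessel should generate 14 thermally, and the uncatalysed [4+2] cycloaddition with the 1,1-dialkyl alkene should give, with the same regiochemistry, the racemic cycloadduct F1. Preparative chromatography of F1 on a chiral stationary phase (supercritical fluid chromatography) separates the (2S)-chroman from the (2R)-enantiomer F2, which is discarded. The route is rejoined at 15.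

Step 4. The phenol is tied up in a hydrogen bond to the formyl group and the ring is less nucleophilic than a simple phenol, so boronate formation and the templated C–C bond formation may stall; untemplated attack para to the hydroxyl may then compete. The fallback sets out from 7 and exchanges nitrogen for oxygen through the quinone methide. A phenol Mannich reaction with N,N-dimethylmethyleneiminium iodide and K2CO3 in CH2Cl2, directed ortho by phenoxide–iminium pairing, should give the Mannich base F3. Methylation with MeI in MeCN gives the quaternary ammonium iodide F4. Warming F4 in aqueous NaHCO3/MeCN expels trimethylamine to give 14, which water captures. The route is rejoined at 9.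

Step 9. Gold-catalysed hydration of the alkyne with the wrong regiochemistry may compete, the reaction may stall at a β-hydroxy ketone, or Lewis acid may promote retro-oxa-Michael opening of the pyran ring. The fallback sets out from 16 and replaces the hydroxyl shift by an acyloxy migration. Acetylation of the tertiary alcohol (Ac2O, Et3N, DMAP, CH2Cl2) gives the propargylic acetate F5. Ph3PAuNTf2 in wet butan-2-one should then trigger the [3,3]-acyloxy shift to the allenyl acetate F6, which is not isolated and is hydrolysed in the same flask to the enone. The route is rejoined at 17.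

**Further compounds**

F1 | step 7 | racemic [8-formyl-5-methoxy-2-methyl-2-[4-methyl-4-(triethylsilyloxy)pent-2-yn-1-yl]-3,4-dihydro-2H-chromen-7-yl]methyl hexadecanoate | CCCCCCCCCCCCCCCC(=O)OCc1cc(OC)c2c(c1C=O)OC(C)(CC#CC(C)(C)O[Si](CC)(CC)CC)CC2
F2 | step 7 | [(2R)-8-formyl-5-methoxy-2-methyl-2-[4-methyl-4-(triethylsilyloxy)pent-2-yn-1-yl]-3,4-dihydro-2H-chromen-7-yl]methyl hexadecanoate | CCCCCCCCCCCCCCCC(=O)OCc1cc(OC)c2c(c1C=O)O[C@@](C)(CC#CC(C)(C)O[Si](CC)(CC)CC)CC2
F3 | step 4 | [4-[(dimethylamino)methyl]-2-formyl-3-hydroxy-5-methoxyphenyl]methyl hexadecanoate | CCCCCCCCCCCCCCCC(=O)OCc1cc(OC)c(CN(C)C)c(O)c1C=O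
F4 | step 4 | [3-formyl-4-(hexadecanoyloxymethyl)-2-hydroxy-6-methoxyphenyl]methyl-trimethylazanium iodide | CCCCCCCCCCCCCCCC(=O)OCc1cc(OC)c(C[N+](C)(C)C)c(O)c1C=O.[I-]
F5 | step 9 | [(2S)-2-(4-acetyloxy-4-methylpent-2-yn-1-yl)-8-formyl-5-methoxy-2-methyl-3,4-dihydro-2H-chromen-7-yl]methyl hexadecanoate | CCCCCCCCCCCCCCCC(=O)OCc1cc(OC)c2c(c1C=O)O[C@](C)(CC#CC(C)(C)OC(C)=O)CC2
F6 | step 9 | [(2S)-2-(2-acetyloxy-4-methylpenta-2,3-dien-1-yl)-8-formyl-5-methoxy-2-methyl-3,4-dihydro-2H-chromen-7-yl]methyl hexadecanoate | CCCCCCCCCCCCCCCC(=O)OCc1cc(OC)c2c(c1C=O)O[C@](C)(CC(OC(C)=O)=C=C(C)C)CC2
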